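## Retrosynthetic overview

1. The target, 5,7-dihydroxy-2-pentadecyl-4H-chromen-4-one, is cut at the exocyclic bond from C2 of the 4-pyranone ring (ring B) to the first chain carbon. This gives a C9 chromone half and a C15 half, taken as pentadecanal.
2. Both carbons are electrophiles by nature: C2 is the β-carbon of the vinylogous ester O1–C2=C3–C4=O, and the chain carbon is a carbonyl carbon. C2 is therefore polarity-reversed into a phosphorus ylide and joined to the aldehyde by Wittig olefination.
3. Enabling feature: the vinylogous ester of ring B. Silylation of the C4 carbonyl oxygen gives an aromatic 1-benzopyrylium whose unsubstituted C2, flanked by the oxonium O1, takes up PPh3. The exocyclic alkene formed afterwards is the silyl dienol ether tautomer of a 2-alkyl-4-pyranone, so desilylation gives the chromone with no redox step.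
4. Ring order: no ring is built. Benzene ring A and pyranone ring B are bought together as 5,7-dihydroxychromone; ring B only passes through its benzopyrylium and 2H-chromene forms and is restored. Both phenols are carried as TBS ethers, so one fluoride treatment ends the key step at the natural product.
5. The C15 aldehyde is made fresh from pentadecan-1-ol, so the route is convergent: two one-step branches, then the union.

Key step: step 3

Remark: the target has no stereocentre and no stereogenic double bond. The only stereo-elements on the way (C2 of the phosphonium salt, the E/Z geometry of the exocyclic alkene) are transient and are erased before the product is reached.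

## Route

Step 1
Reactants: 1 5,7-dihydroxy-4H-chromen-4-one (5,7-dihydroxychromone)
Product: 2 5,7-bis[(tert-butyldimethylsilyl)oxy]-4H-chromen-4-one
Conditions: TBSOTf (2.3 equiv), 2,6-lutidine (3 equiv), CH2Cl2, 0 °C → rt; aq. NaHCO3 work-up
Reagents that add atoms: tert-butyldimethylsilyl trifluoromethanesulfonate (TBSOTf), CC(C)(C)[Si](C)(C)OS(=O)(=O)C(F)(F)F
Why: O-silylation of phenols with a silyl triflate, which is reactive enough for the hydrogen-bonded 5-OH as well as the 7-OH, while any O4-silylated benzopyrylium should revert to the chromone on bicarbonate work-up.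

Step 2
Reactants: 3 pentadecan-1-ol
Product: 4 pentadecanal
Conditions: TEMPO (10 mol %), PhI(OAc)2 (1.1 equiv), CH2Cl2, rt
Reagents that add atoms: none
Why: oxoammonium-mediated (TEMPO/PhI(OAc)2) oxidation of a primary alcohol, which in dry CH2Cl2 forms no aldehyde hydrate and should therefore stop at the aldehyde, to be used fresh.

Step 3
Reactants: 2 5,7-bis[(tert-butyldimethylsilyl)oxy]-4H-chromen-4-one; 4 pentadecanal
Product: 9 5,7-dihydroxy-2-pentadecyl-4H-chromen-4-one (the target), via benzopyrylium triflate 5 (not isolated), via phosphonium triflate 6 (not isolated), via phosphonium ylide 7 (not isolated), via silyl dienol ether 8 (not isolated)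
Conditions: TBSOTf (1.05 equiv), CH2Cl2, rt; PPh3 (1.1 equiv), 0 °C → rt; solvent exchange to THF; LiN(SiMe3)2 (1.05 equiv), -78 °C; 4 (1.1 equiv), -78 °C → rt; Bu4NF (3.5 equiv), AcOH, 0 °C → rt; 1 M HCl work-up
Reagents that add atoms: none
Why: Silylation of the C4 carbonyl oxygen of the vinylogous ester in ring B converts 2 into the aromatic benzopyrylium 5, PPh3 adds at its unsubstituted C2 next to the oxonium O1 to give 6, and LiN(SiMe3)2 removes the C2–H to give ylide 7, so that the natively electrophilic C2 now attacks the carbonyl carbon of 4 and the oxaphosphetane collapses to alkene 8 and Ph3PO (Wittig olefination with polarity reversal at C2). Alkene 8 is the silyl dienol ether of the target, so fluoride strips all three silyl groups and protonation at the former aldehyde carbon, completed by the acidic work-up, restores the 4-pyranone; the chromone oxidation level is reached without a redox step and both phenols are released in the same flask. The closest known reaction type is the Wittig olefination of α-alkoxy phosphonium ylides made from oxocarbenium ions and PPh3, which includes (4-silyloxy-2H-chromen-2-yl)phosphonium ylides generated from simple chromones and a silyl triflate and their reaction with aldehydes. No ring is closed and no stereocentre is created: C2 of 6 is a transient racemic centre that becomes trigonal in 7, and the E/Z geometry of 8 is erased by the tautomerisation. The step needs phosphine attack at C2 and not C4, deprotonation and not addition by the base, olefination and not enolisation of 4, and final protonation at the chain terminus; these should be secured by the silyloxy-bearing, peri-hindered C4, by the hindered amide base and the single acidic C–H of 6, by the low temperature and the carbonyl affinity of non-stabilised α-oxy ylides, and by the aromatic, conjugated 4-pyranone as thermodynamic sink.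

## Compound list

1 | 5,7-dihydroxy-4H-chromen-4-one (5,7-dihydroxychromone) | O=c1ccoc2cc(O)cc(O)c12 | starting material
2 | 5,7-bis[(tert-butyldimethylsilyl)oxy]-4H-chromen-4-one | O=c1ccoc2cc(O[Si](C)(C)C(C)(C)C)cc(O[Si](C)(C)C(C)(C)C)c12 | intermediate
3 | pentadecan-1-ol | CCCCCCCCCCCCCCCO | starting material
4 | pentadecanal | CCCCCCCCCCCCCCC=O | intermediate
5 | 4,5,7-tris[(tert-butyldimethylsilyl)oxy]chromenylium (1-benzopyrylium) trifluoromethanesulfonate, formed in the flask in step 3 | CC(C)(C)[Si](C)(C)Oc1cc[o+]c2cc(O[Si](C)(C)C(C)(C)C)cc(O[Si](C)(C)C(C)(C)C)c12.[O-]S(=O)(=O)C(F)(F)F | intermediate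
6 | {4,5,7-tris[(tert-butyldimethylsilyl)oxy]-2H-chromen-2-yl}triphenylphosphonium trifluoromethanesulfonate, racemic at C2, formed in the flask in step 3 | CC(C)(C)[Si](C)(C)OC1=CC([P+](c2ccccc2)(c2ccccc2)c2ccccc2)Oc2cc(O[Si](C)(C)C(C)(C)C)cc(O[Si](C)(C)C(C)(C)C)c12.[O-]S(=O)(=O)C(F)(F)F | intermediate
7 | 4,5,7-tris[(tert-butyldimethylsilyl)oxy]-2-(triphenyl-λ5-phosphanylidene)-2H-chromene (the ylide of 6), formed in the flask in step 3 | CC(C)(C)[Si](C)(C)OC1=CC(=P(c2ccccc2)(c2ccccc2)c2ccccc2)Oc2cc(O[Si](C)(C)C(C)(C)C)cc(O[Si](C)(C)C(C)(C)C)c12 | intermediate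
8 | 4,5,7-tris[(tert-butyldimethylsilyl)oxy]-2-pentadecylidene-2H-chromene, E/Z mixture (geometry left open), formed in the flask in step 3 | CCCCCCCCCCCCCCC=C1C=C(O[Si](C)(C)C(C)(C)C)c2c(O[Si](C)(C)C(C)(C)C)cc(O[Si](C)(C)C(C)(C)C)cc2O1 | intermediate
9 | 5,7-dihydroxy-2-pentadecyl-4H-chromen-4-one (CNP0299330.0) | CCCCCCCCCCCCCCCc1cc(=O)c2c(O)cc(O)cc2o1 | target

## Step count and risks

Total step count: 3. Longest linear sequence: 2 steps (step 1 then step 3, or step 2 then step 3).

Steps most likely to fail:

Step 3. The electron-rich, 5,7-dioxygenated benzopyrylium may be captured incompletely by PPh3, so that the amide base adds to residual pyrylium. The ylide may also enolise the aldehyde instead of olefinating it; either process returns chromone after work-up. The fallback makes the same bond with normal polarity by known chemistry; it sets out from compound 2 and comes back to the route at compound 9. 1-Bromopentadecane (CCCCCCCCCCCCCCCBr) is converted with Mg turnings in THF into C15H31MgBr. This is added to 2 under CuBr·SMe2 catalysis in the presence of Me3SiCl at -78 °C (copper-catalysed conjugate addition to the chromone enone with silyl trapping). The expected product is the racemic silyl enol ether 5,7-bis[(tert-butyldimethylsilyl)oxy]-2-pentadecyl-4-(trimethylsilyloxy)-2H-chromene F1. Saegusa–Ito dehydrosilylation of F1 with Pd(OAc)2 in MeCN should give 5,7-bis[(tert-butyldimethylsilyl)oxy]-2-pentadecyl-4H-chromen-4-one F2. Bu4NF/AcOH in THF then removes both silyl ethers to give 9.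

Step 1. Silylation may stall at the hydrogen-bonded 5-OH, or the labile peri 5-O-silyl group may be lost by hydrolysis during work-up and chromatography, giving mixtures of mono- and bis-silyl ethers. The fallback changes the protecting-group plan to methyl ethers removed at the end; it sets out from compound 1 and comes back to the route at compound 9. Compound 1 is dimethylated (MeI, K2CO3, DMF, 60 °C) to 5,7-dimethoxy-4H-chromen-4-one F3. F3 is taken with compound 4 through the sequence of step 3 (TBSOTf; PPh3; LiN(SiMe3)2; 4). The intermediates are: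
- 4-[(tert-butyldimethylsilyl)oxy]-5,7-dimethoxychromenylium trifluoromethanesulfonate F4;
- {4-[(tert-butyldimethylsilyl)oxy]-5,7-dimethoxy-2H-chromen-2-yl}triphenylphosphonium trifluoromethanesulfonate F5;
- its ylide 4-[(tert-butyldimethylsilyl)oxy]-5,7-dimethoxy-2-(triphenyl-λ5-phosphanylidene)-2H-chromene F6;
- 4-[(tert-butyldimethylsilyl)oxy]-5,7-dimethoxy-2-pentadecylidene-2H-chromene F7.

An aqueous HCl quench in place of fluoride should give 5,7-dimethoxy-2-pentadecyl-4H-chromen-4-one F8. BBr3 in CH2Cl2 (-78 °C → rt) then cleaves both methyl ethers to give 9.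

Step 2. The aldehyde may be over-oxidised to the carboxylic acid, or may autoxidise and trimerise on standing, so that step 3 receives less aldehyde than calculated. The fallback replaces alcohol oxidation by oxidative cleavage of an alkene. It does not start from a numbered compound: it sets out from commercial hexadec-1-ene (C=CCCCCCCCCCCCCCC) in place of compound 3 and comes back to the route at compound 4. Ozonolysis in CH2Cl2 at -78 °C should give the secondary ozonide 3-tetradecyl-1,2,4-trioxolane F9, which is reduced in the same flask with PPh3 to compound 4 and formaldehyde.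

## Further compounds

F1 | step 3 | 5,7-bis[(tert-butyldimethylsilyl)oxy]-2-pentadecyl-4-(trimethylsilyloxy)-2H-chromene, racemic | CCCCCCCCCCCCCCCC1C=C(O[Si](C)(C)C)c2c(O[Si](C)(C)C(C)(C)C)cc(O[Si](C)(C)C(C)(C)C)cc2O1
F2 | step 3 | 5,7-bis[(tert-butyldimethylsilyl)oxy]-2-pentadecyl-4H-chromen-4-one | CCCCCCCCCCCCCCCc1cc(=O)c2c(O[Si](C)(C)C(C)(C)C)cc(O[Si](C)(C)C(C)(C)C)cc2o1
F3 | step 1 | 5,7-dimethoxy-4H-chromen-4-one | O=c1ccoc2cc(OC)cc(OC)c12
F4 | step 1 | 4-[(tert-butyldimethylsilyl)oxy]-5,7-dimethoxychromenylium trifluoromethanesulfonate | CC(C)(C)[Si](C)(C)Oc1cc[o+]c2cc(OC)cc(OC)c12.[O-]S(=O)(=O)C(F)(F)F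
F5 | step 1 | {4-[(tert-butyldimethylsilyl)oxy]-5,7-dimethoxy-2H-chromen-2-yl}triphenylphosphonium trifluoromethanesulfonate, racemic | CC(C)(C)[Si](C)(C)OC1=CC([P+](c2ccccc2)(c2ccccc2)c2ccccc2)Oc2cc(OC)cc(OC)c12.[O-]S(=O)(=O)C(F)(F)F
F6 | step 1 | 4-[(tert-butyldimethylsilyl)oxy]-5,7-dimethoxy-2-(triphenyl-λ5-phosphanylidene)-2H-chromene | CC(C)(C)[Si](C)(C)OC1=CC(=P(c2ccccc2)(c2ccccc2)c2ccccc2)Oc2cc(OC)cc(OC)c12
F7 | step 1 | 4-[(tert-butyldimethylsilyl)oxy]-5,7-dimethoxy-2-pentadecylidene-2H-chromene, E/Z mixture | CCCCCCCCCCCCCCC=C1C=C(O[Si](C)(C)C(C)(C)C)c2c(OC)cc(OC)cc2O1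
F8 | step 1 | 5,7-dimethoxy-2-pentadecyl-4H-chromen-4-one | CCCCCCCCCCCCCCCc1cc(=O)c2c(OC)cc(OC)cc2o1
F9 | step 2 | 3-tetradecyl-1,2,4-trioxolane, racemic | CCCCCCCCCCCCCCC1OCOO1
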